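Atoms carry daucane numbers: C1 is the methyl-bearing ring-fusion carbon, C5 the ring-fusion CH, C6 the ester carbinol, C7=C8 the ring alkene, C9 the free carbinol and C10 the ring CH2. The route rests on cutting the seven-membered ring at C6–C7 and C9–C10: in the ene-1,4-diol unit C6(O)–C7=C8–C9(O) each bond joins a carbinol carbon to a carbon that can be made nucleophilic at chromium. One flask unites cyclopentane 9 (C10 iodomethyl group, C6 formyl group) with the (Z)-iodoenal 13: cobalt-catalysed alkylchromium addition makes C9–C10, nickel-catalysed Nozaki–Hiyama–Kishi closure makes C6–C7 and the cycloheptene.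

Key step: step 9

Assumption: the catalyst antipodes named in steps 2 and 12 are those expected from the accepted transition-state models; if either step shows the opposite sense, its mirror-image catalyst is used.

Step 1
Reactants: 1 3-methylbut-1-yne; 2 ethene
Product: 3 2-(propan-2-yl)buta-1,3-diene
Conditions: ethene (1 atm), second-generation Grubbs catalyst RuCl2(=CHPh)(PCy3)(H2IMes) (3 mol %), CH2Cl2, 23 °C; diene used as a solution
Reagents that add atoms: none
Why: Ethene–alkyne cross enyne metathesis of a terminal alkyne is a known route to 2-substituted buta-1,3-dienes; no stereocentre is formed.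

Step 2
Reactants: 3 2-(propan-2-yl)buta-1,3-diene; 4 2-methylprop-2-enal
Product: 5 (1S)-1-methyl-4-(propan-2-yl)cyclohex-3-ene-1-carbaldehyde
Conditions: (S)-1-(2-methylphenyl)-3,3-diphenyltetrahydro-1H,3H-pyrrolo[1,2-c][1,3,2]oxazaborole (20 mol %), Tf2NH (20 mol %), CH2Cl2, −78 to −40 °C
Reagents that add atoms: none
Why: Enantioselective Diels–Alder reaction under chiral oxazaborolidinium catalysis; the 2-substituted diene adds with "para" orientation and the catalyst shields one face of the enal, which sets the quaternary C1.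

Step 3
Reactants: 5 (1S)-1-methyl-4-(propan-2-yl)cyclohex-3-ene-1-carbaldehyde
Product: 6 [(1S)-1-methyl-4-(propan-2-yl)cyclohex-3-en-1-yl]methanol
Conditions: NaBH4, MeOH, 0 °C
Reagents that add atoms: none
Why: Hydride reduction of the aldehyde; the quaternary centre is untouched.

Step 4
Reactants: 6 [(1S)-1-methyl-4-(propan-2-yl)cyclohex-3-en-1-yl]methanol
Product: 7 (4S)-4-(iodomethyl)-4-methyl-1-(propan-2-yl)cyclohex-1-ene
Conditions: PPh3, I2, imidazole, toluene, 80 °C
Reagents that add atoms: iodine, II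
Why: Appel-type iodination (Garegg–Samuelsson conditions) through the alkoxyphosphonium ion; heating compensates for slow substitution next to the quaternary carbon.

Step 5
Reactants: 7 (4S)-4-(iodomethyl)-4-methyl-1-(propan-2-yl)cyclohex-1-ene
Product: 8 (3S)-3-(iodomethyl)-3,7-dimethyl-6-oxooctanal
Conditions: O3, pyridine (3 equiv), CH2Cl2, −78 °C
Reagents that add atoms: ozone, [O-][O+]=O
Why: Ozonolysis of the only alkene with pyridine as in situ reductant should give the isopropyl ketone (C4) and the aldehyde (C6) directly; the trisubstituted alkene reacts far faster than the alkyl iodide.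

Step 6
Reactants: 8 (3S)-3-(iodomethyl)-3,7-dimethyl-6-oxooctanal
Product: 9 (1R,2R,5S)-2-hydroxy-5-(iodomethyl)-5-methyl-2-(propan-2-yl)cyclopentane-1-carbaldehyde
Conditions: proline (30 mol %, antipode chosen to give the C4 configuration of 9), CH2Cl2, 23 °C; used without chromatography
Reagents that add atoms: none
Why: Proline-catalysed intramolecular enolexo aldol reaction (aldehyde enamine onto the isopropyl ketone, the cyclisation mode known from the limonene keto-aldehyde); because CH3 and CH2I at C1 give almost no substrate bias, the catalyst selects the ketone face and fixes C4, and the formyl-bearing C5 equilibrates through the enamine to the epimer with CHO trans to isopropyl and cis to the OH.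

Step 7
Reactants: 10 prop-2-yn-1-ol
Product: 12 (2Z)-3-iodo-2-methylprop-2-en-1-ol, via alkenylmagnesium alkoxide 11 (not isolated)
Conditions: MeMgBr (3 equiv), CuI (10 mol %), THF, −10 to 23 °C; then I2, −40 to 0 °C
Reagents that add atoms: methylmagnesium bromide, C[Mg]Br; iodine, II
Why: Copper-catalysed anti-carbomagnesiation of the propargylic alkoxide (Duboudin reaction) places CH3 on the inner carbon and magnesium on the terminal carbon cis to CH2O through a five-membered chelate; iodinolysis with retention gives the (Z)-iodide.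

Step 8
Reactants: 12 (2Z)-3-iodo-2-methylprop-2-en-1-ol
Product: 13 (2Z)-3-iodo-2-methylprop-2-enal
Conditions: MnO2, CH2Cl2, 23 °C, dark; used at once
Reagents that add atoms: none
Why: Allylic oxidation with MnO2; the (Z)-geometry should be kept when light and acid are excluded.

Step 9
Reactants: 9 (1R,2R,5S)-2-hydroxy-5-(iodomethyl)-5-methyl-2-(propan-2-yl)cyclopentane-1-carbaldehyde; 13 (2Z)-3-iodo-2-methylprop-2-enal
Product: 15 (3R,3aS,4S,8aR)-6,8a-dimethyl-3-(propan-2-yl)-1,2,3,3a,4,7,8,8a-octahydroazulene-3,4,7-triol (both C-7 epimers), via iodoalkenyl carbinol aldehyde 14 (not isolated)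
Conditions: 13 (1.3 equiv), CrCl2 (8 equiv), cobalt phthalocyanine CoPc (C32H16CoN8, 10 mol %), DMF, 23 °C; then dilution, NiCl2 (2 mol %), 23 °C; aqueous sodium serinate work-up
Reagents that add atoms: none
Why: Divalent chromium with CoPc turns the neopentyl-type C–I bond of 9 into an alkylchromium reagent (Takai-type alkyl Nozaki–Hiyama reaction) that adds 1,2 to the unhindered enal 13, forming C9–C10 and the alkoxide of 14; NiCl2 is then added so that the alkenyl iodide enters the Nozaki–Hiyama–Kishi cycle and the alkenylchromium adds to the formyl group, forming C6–C7. Both events unite two electrophilic carbons (halide carbon and carbonyl carbon) by polarity reversal at chromium and are known individually; here they run in sequence in one flask. The seven-membered ring closes by 7-exo-trig addition of C7 to the C6 carbonyl, the (Z)-alkene already holding C6 and C9 cis. C6 is set by the adjacent C5: the formyl group, held syn to the tertiary hydroxyl by chelation or hydrogen bonding, is attacked on the face away from quaternary C1, which should give the 6S alkoxide. C9 forms without control, and both epimers are carried to the ketone in step 10 and reset in step 12. The step needs chemoselectivity between two aldehydes and two iodides: steric shielding of the formyl group of 9, the trans placement of CH2I and CHO on the ring (no four-membered closure) and the delayed addition of nickel (no alkenylchromium while free enal is present) secure it.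

Step 10
Reactants: 15 (3R,3aS,4S,8aR)-6,8a-dimethyl-3-(propan-2-yl)-1,2,3,3a,4,7,8,8a-octahydroazulene-3,4,7-triol (both C-7 epimers)
Product: 16 (3R,3aS,4S,8aR)-3,4-dihydroxy-6,8a-dimethyl-3-(propan-2-yl)-2,3,3a,4,8,8a-hexahydroazulen-7(1H)-one
Conditions: TEMPO (10 mol %), PhI(OAc)2 (1.1 equiv), CH2Cl2, 0 °C
Reagents that add atoms: none
Why: Oxoammonium (TEMPO) oxidation is very sensitive to hindrance, so the C9 carbinol next to a CH2 group should react before the C6 carbinol flanked by the ring-fusion carbon and two quaternary centres; both C9 epimers converge on one enone.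

Step 11
Reactants: 16 (3R,3aS,4S,8aR)-3,4-dihydroxy-6,8a-dimethyl-3-(propan-2-yl)-2,3,3a,4,8,8a-hexahydroazulen-7(1H)-one; 17 4-(acetyloxy)-3-methoxybenzoic acid
Product: 18 (3R,3aS,4S,8aR)-3-hydroxy-6,8a-dimethyl-7-oxo-3-(propan-2-yl)-1,2,3,3a,4,7,8,8a-octahydroazulen-4-yl 4-(acetyloxy)-3-methoxybenzoate
Conditions: N,N'-diisopropylcarbodiimide, DMAP, CH2Cl2, 23 °C
Reagents that add atoms: none
Why: Steglich esterification of the only acylable hydroxyl group: C9 is masked as the ketone and the tertiary C4 hydroxyl does not react; C6 keeps its configuration.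

Step 12
Reactants: 18 (3R,3aS,4S,8aR)-3-hydroxy-6,8a-dimethyl-7-oxo-3-(propan-2-yl)-1,2,3,3a,4,7,8,8a-octahydroazulen-4-yl 4-(acetyloxy)-3-methoxybenzoate
Product: 19 (3R,3aS,4S,7S,8aR)-3,7-dihydroxy-6,8a-dimethyl-3-(propan-2-yl)-1,2,3,3a,4,7,8,8a-octahydroazulen-4-yl 4-(acetyloxy)-3-methoxybenzoate
Conditions: (R)-1-methyl-3,3-diphenyltetrahydro-1H,3H-pyrrolo[1,2-c][1,3,2]oxazaborole (1 equiv), catecholborane (3 equiv), toluene, −78 °C
Reagents that add atoms: none
Why: Corey–Bakshi–Shibata 1,2-reduction of the 2-methyl enone: the oxazaborolidine delivers hydride to the face set by the catalyst with the alkenyl arm as the large group, which should fix C9 as S under reagent control.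

Step 13
Reactants: 19 (3R,3aS,4S,7S,8aR)-3,7-dihydroxy-6,8a-dimethyl-3-(propan-2-yl)-1,2,3,3a,4,7,8,8a-octahydroazulen-4-yl 4-(acetyloxy)-3-methoxybenzoate
Product: 20 (3R,3aS,4S,7S,8aR)-3,7-dihydroxy-6,8a-dimethyl-3-(propan-2-yl)-1,2,3,3a,4,7,8,8a-octahydroazulen-4-yl 4-hydroxy-3-methoxybenzoate
Conditions: K2CO3 (0.2 equiv), MeOH, 0 °C
Reagents that add atoms: none
Why: Base-catalysed methanolysis of the phenyl acetate, far faster than cleavage of the hindered secondary aryl ester, frees the phenol.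

Compound list
1 | 3-methylbut-1-yne | CC(C)C#C | starting material
2 | ethene | C=C | starting material
3 | 2-(propan-2-yl)buta-1,3-diene | C=CC(=C)C(C)C | intermediate
4 | 2-methylprop-2-enal | CC(=C)C=O | starting material
5 | (1S)-1-methyl-4-(propan-2-yl)cyclohex-3-ene-1-carbaldehyde | O=C[C@@]1(C)CCC(C(C)C)=CC1 | intermediate
6 | [(1S)-1-methyl-4-(propan-2-yl)cyclohex-3-en-1-yl]methanol | OC[C@@]1(C)CCC(C(C)C)=CC1 | intermediate
7 | (4S)-4-(iodomethyl)-4-methyl-1-(propan-2-yl)cyclohex-1-ene | IC[C@@]1(C)CCC(C(C)C)=CC1 | intermediate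
8 | (3S)-3-(iodomethyl)-3,7-dimethyl-6-oxooctanal | O=CC[C@@](C)(CI)CCC(=O)C(C)C | intermediate
9 | (1R,2R,5S)-2-hydroxy-5-(iodomethyl)-5-methyl-2-(propan-2-yl)cyclopentane-1-carbaldehyde | IC[C@@]1(C)CC[C@@](O)(C(C)C)[C@@H]1C=O | intermediate
10 | prop-2-yn-1-ol | C#CCO | starting material
11 | bromomagnesium (2Z)-3-(bromomagnesio)-2-methylprop-2-en-1-olate | Br[Mg]OC/C(C)=C\[Mg]Br | intermediate
12 | (2Z)-3-iodo-2-methylprop-2-en-1-ol | OC/C(C)=C\I | intermediate
13 | (2Z)-3-iodo-2-methylprop-2-enal | O=C/C(C)=C\I | intermediate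
14 | (1R,2R,5R)-2-hydroxy-5-[(3Z)-2-hydroxy-4-iodo-3-methylbut-3-en-1-yl]-5-methyl-2-(propan-2-yl)cyclopentane-1-carbaldehyde (both side-chain carbinol epimers) | O=C[C@H]1[C@](O)(C(C)C)CC[C@]1(C)CC(O)/C(C)=C\I | intermediate
15 | (3R,3aS,4S,8aR)-6,8a-dimethyl-3-(propan-2-yl)-1,2,3,3a,4,7,8,8a-octahydroazulene-3,4,7-triol (both C-7 epimers) | O[C@H]1C=C(C)C(O)C[C@@]2(C)CC[C@@](O)(C(C)C)[C@H]12 | intermediate
16 | (3R,3aS,4S,8aR)-3,4-dihydroxy-6,8a-dimethyl-3-(propan-2-yl)-2,3,3a,4,8,8a-hexahydroazulen-7(1H)-one | O[C@H]1C=C(C)C(=O)C[C@@]2(C)CC[C@@](O)(C(C)C)[C@H]12 | intermediate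
17 | 4-(acetyloxy)-3-methoxybenzoic acid | COc1cc(C(=O)O)ccc1OC(C)=O | starting material
18 | (3R,3aS,4S,8aR)-3-hydroxy-6,8a-dimethyl-7-oxo-3-(propan-2-yl)-1,2,3,3a,4,7,8,8a-octahydroazulen-4-yl 4-(acetyloxy)-3-methoxybenzoate | COc1cc(C(=O)O[C@H]2C=C(C)C(=O)C[C@@]3(C)CC[C@@](O)(C(C)C)[C@H]23)ccc1OC(C)=O | intermediate
19 | (3R,3aS,4S,7S,8aR)-3,7-dihydroxy-6,8a-dimethyl-3-(propan-2-yl)-1,2,3,3a,4,7,8,8a-octahydroazulen-4-yl 4-(acetyloxy)-3-methoxybenzoate | COc1cc(C(=O)O[C@H]2C=C(C)[C@@H](O)C[C@@]3(C)CC[C@@](O)(C(C)C)[C@H]23)ccc1OC(C)=O | intermediate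
20 | (3R,3aS,4S,7S,8aR)-3,7-dihydroxy-6,8a-dimethyl-3-(propan-2-yl)-1,2,3,3a,4,7,8,8a-octahydroazulen-4-yl 4-hydroxy-3-methoxybenzoate | COc1cc(C(=O)O[C@H]2C=C(C)[C@@H](O)C[C@@]3(C)CC[C@@](O)(C(C)C)[C@H]23)ccc1O | target

Total step count: 13. Longest linear sequence: 11 steps (steps 1 to 6 and 9 to 13); steps 7 and 8 form the short branch.

Steps most likely to fail

Step 9. The alkylchromium reagent may form sluggishly from the neopentyl-type iodide, the intermolecular addition may lose out to oligomerisation or to early activation of the alkenyl iodide, and facial control in the ring closure may be low. The fallback sets out from 9 (with 13) and comes back at 16; it makes C9–C10 with an organolithium and closes the ring in a separate step at the ketone level. NaBH4 reduction of 9 gives the diol (1R,2S,3S)-2-(hydroxymethyl)-3-(iodomethyl)-3-methyl-1-(propan-2-yl)cyclopentan-1-ol F1. TESCl and imidazole protect the primary hydroxyl to give the silyl ether (1R,2S,3S)-3-(iodomethyl)-3-methyl-1-(propan-2-yl)-2-{[(triethylsilyl)oxy]methyl}cyclopentan-1-ol F2. Iodine–lithium exchange with t-BuLi (Et2O–pentane, −78 °C, one extra equivalent for the tertiary alkoxide) and addition to 13 give the allylic alcohol (1R,2S,3R)-3-[(3Z)-2-hydroxy-4-iodo-3-methylbut-3-en-1-yl]-3-methyl-1-(propan-2-yl)-2-{[(triethylsilyl)oxy]methyl}cyclopentan-1-ol F3. MnO2 oxidises it to the enone (3Z)-1-[(1R,2S,3R)-3-hydroxy-1-methyl-3-(propan-2-yl)-2-{[(triethylsilyl)oxy]methyl}cyclopentyl]-4-iodo-3-methylbut-3-en-2-one F4. HF·pyridine removes the silyl group to give the primary alcohol (3Z)-1-[(1R,2S,3R)-3-hydroxy-2-(hydroxymethyl)-1-methyl-3-(propan-2-yl)cyclopentyl]-4-iodo-3-methylbut-3-en-2-one F5. Dess–Martin periodinane gives the aldehyde (1R,2R,5R)-2-hydroxy-5-[(3Z)-4-iodo-3-methyl-2-oxobut-3-en-1-yl]-5-methyl-2-(propan-2-yl)cyclopentane-1-carbaldehyde F6, and an intramolecular Nozaki–Hiyama–Kishi reaction (CrCl2, NiCl2 cat., DMSO) closes it to 16.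

Step 6. Catalyst control over the ketone face may be weak for a five-membered enolexo closure, and the aldol may lose water. The fallback sets out from 8 and comes back at 9; it replaces catalyst-controlled C–C formation by a reagent-controlled epoxidation. Piperidine and acetic acid condense 8 to the enal (5S)-5-(iodomethyl)-5-methyl-2-(propan-2-yl)cyclopent-1-ene-1-carbaldehyde F7. NaBH4 with CeCl3 gives the allylic alcohol [(5S)-5-(iodomethyl)-5-methyl-2-(propan-2-yl)cyclopent-1-en-1-yl]methanol F8. Sharpless asymmetric epoxidation (Ti(OiPr)4, diethyl tartrate, t-BuOOH), with the tartrate antipode that delivers oxygen to the face cis to the C1 methyl group, gives the epoxy alcohol [(1S,2S,5R)-2-(iodomethyl)-2-methyl-5-(propan-2-yl)-6-oxabicyclo[3.1.0]hexan-1-yl]methanol F9. SO3·pyridine in DMSO gives the epoxy aldehyde (1R,2S,5R)-2-(iodomethyl)-2-methyl-5-(propan-2-yl)-6-oxabicyclo[3.1.0]hexane-1-carbaldehyde F10. SmI2 (THF–MeOH, −90 °C) cleaves the C–O bond next to the carbonyl and, after equilibration of the formyl-bearing centre, gives 9.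

Step 10. The oxidation may not discriminate well enough between the two allylic alcohols, so that the C6 carbinol is also oxidised. The fallback sets out from 15 and comes back at 18; it differentiates the two hydroxyls by silylation instead of by oxidation rate. TBSCl and imidazole silylate the less hindered C9 hydroxyl to give (3R,3aS,4S,8aR)-7-{[tert-butyl(dimethyl)silyl]oxy}-6,8a-dimethyl-3-(propan-2-yl)-1,2,3,3a,4,7,8,8a-octahydroazulene-3,4-diol F11. Esterification with 17 (N,N'-diisopropylcarbodiimide, DMAP) gives (3R,3aS,4S,8aR)-7-{[tert-butyl(dimethyl)silyl]oxy}-3-hydroxy-6,8a-dimethyl-3-(propan-2-yl)-1,2,3,3a,4,7,8,8a-octahydroazulen-4-yl 4-(acetyloxy)-3-methoxybenzoate F12. HF·pyridine gives (3R,3aS,4S,8aR)-3,7-dihydroxy-6,8a-dimethyl-3-(propan-2-yl)-1,2,3,3a,4,7,8,8a-octahydroazulen-4-yl 4-(acetyloxy)-3-methoxybenzoate F13 as both C-7 epimers, and Dess–Martin periodinane oxidises it to 18.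

Further compounds
F1 | step 9 | (1R,2S,3S)-2-(hydroxymethyl)-3-(iodomethyl)-3-methyl-1-(propan-2-yl)cyclopentan-1-ol | IC[C@@]1(C)CC[C@@](O)(C(C)C)[C@@H]1CO
F2 | step 9 | (1R,2S,3S)-3-(iodomethyl)-3-methyl-1-(propan-2-yl)-2-{[(triethylsilyl)oxy]methyl}cyclopentan-1-ol | IC[C@@]1(C)CC[C@@](O)(C(C)C)[C@@H]1CO[Si](CC)(CC)CC
F3 | step 9 | (1R,2S,3R)-3-[(3Z)-2-hydroxy-4-iodo-3-methylbut-3-en-1-yl]-3-methyl-1-(propan-2-yl)-2-{[(triethylsilyl)oxy]methyl}cyclopentan-1-ol (both side-chain carbinol epimers) | OC(C[C@@]1(C)CC[C@@](O)(C(C)C)[C@@H]1CO[Si](CC)(CC)CC)/C(C)=C\I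
F4 | step 9 | (3Z)-1-[(1R,2S,3R)-3-hydroxy-1-methyl-3-(propan-2-yl)-2-{[(triethylsilyl)oxy]methyl}cyclopentyl]-4-iodo-3-methylbut-3-en-2-one | O=C(C[C@@]1(C)CC[C@@](O)(C(C)C)[C@@H]1CO[Si](CC)(CC)CC)/C(C)=C\I
F5 | step 9 | (3Z)-1-[(1R,2S,3R)-3-hydroxy-2-(hydroxymethyl)-1-methyl-3-(propan-2-yl)cyclopentyl]-4-iodo-3-methylbut-3-en-2-one | O=C(C[C@@]1(C)CC[C@@](O)(C(C)C)[C@@H]1CO)/C(C)=C\I
F6 | step 9 | (1R,2R,5R)-2-hydroxy-5-[(3Z)-4-iodo-3-methyl-2-oxobut-3-en-1-yl]-5-methyl-2-(propan-2-yl)cyclopentane-1-carbaldehyde | O=C(C[C@@]1(C)CC[C@@](O)(C(C)C)[C@@H]1C=O)/C(C)=C\I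
F7 | step 6 | (5S)-5-(iodomethyl)-5-methyl-2-(propan-2-yl)cyclopent-1-ene-1-carbaldehyde | O=CC1=C(C(C)C)CC[C@]1(C)CI
F8 | step 6 | [(5S)-5-(iodomethyl)-5-methyl-2-(propan-2-yl)cyclopent-1-en-1-yl]methanol | OCC1=C(C(C)C)CC[C@]1(C)CI
F9 | step 6 | [(1S,2S,5R)-2-(iodomethyl)-2-methyl-5-(propan-2-yl)-6-oxabicyclo[3.1.0]hexan-1-yl]methanol | OC[C@@]12O[C@@]2(C(C)C)CC[C@]1(C)CI
F10 | step 6 | (1R,2S,5R)-2-(iodomethyl)-2-methyl-5-(propan-2-yl)-6-oxabicyclo[3.1.0]hexane-1-carbaldehyde | O=C[C@@]12O[C@@]2(C(C)C)CC[C@]1(C)CI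
F11 | step 10 | (3R,3aS,4S,8aR)-7-{[tert-butyl(dimethyl)silyl]oxy}-6,8a-dimethyl-3-(propan-2-yl)-1,2,3,3a,4,7,8,8a-octahydroazulene-3,4-diol (both C-7 epimers) | O[C@H]1C=C(C)C(O[Si](C)(C)C(C)(C)C)C[C@@]2(C)CC[C@@](O)(C(C)C)[C@H]12
F12 | step 10 | (3R,3aS,4S,8aR)-7-{[tert-butyl(dimethyl)silyl]oxy}-3-hydroxy-6,8a-dimethyl-3-(propan-2-yl)-1,2,3,3a,4,7,8,8a-octahydroazulen-4-yl 4-(acetyloxy)-3-methoxybenzoate (both C-7 epimers) | COc1cc(C(=O)O[C@H]2C=C(C)C(O[Si](C)(C)C(C)(C)C)C[C@@]3(C)CC[C@@](O)(C(C)C)[C@H]23)ccc1OC(C)=O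
F13 | step 10 | (3R,3aS,4S,8aR)-3,7-dihydroxy-6,8a-dimethyl-3-(propan-2-yl)-1,2,3,3a,4,7,8,8a-octahydroazulen-4-yl 4-(acetyloxy)-3-methoxybenzoate (both C-7 epimers) | COc1cc(C(=O)O[C@H]2C=C(C)C(O)C[C@@]3(C)CC[C@@](O)(C(C)C)[C@H]23)ccc1OC(C)=O
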